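## Retrosynthetic overview

- The strategy rests on ring D, the five-membered lactol lactone on ring B (ring B carbons: B1 ether O, B2 ester O, B3 CH3, B4 OH, B5 lactone carbonyl, B6 lactol carbon). The lactol carbon on B6 is the only stereocenter; it epimerizes as a free lactol but is fixed as an O-benzyl acetal, and the lactone carbonyl on B5 is a one-carbon unit that CO can supply.
- Target 21 is therefore traced to the (R) benzyl acetal 20 (hydrogenolysis), and 20 to bromo aldehyde depsidone 18, benzyl alcohol and CO (enantioselective carbonylative acetalization forming B5–C(=O) and C(=O)–O).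
- Ring C, the seven-membered lactone of 18, comes from lactonization of the ring A carboxyl onto the B2 oxygen of a diaryl ether acid. The bond from the ring A ether oxygen to B1 is made by Smiles rearrangement of depside 15.
- Depside 15 is the ester of ring A acid 7 (from methyl orsellinate) and ring B phenol 14 (from 2,4-dihydroxy-3-methylbenzaldehyde).
- Ring order: rings A and B are bought as arenes, ring C is closed in step 14, ring D last in step 15.

Key step: step 15

Assumption: which enantiomer of the ligand gives the (R) acetal must be found by trial; the route is written for that enantiomer of DTBM-SEGPHOS. The free lactol is taken to hold its configuration only in neutral, aprotic media.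

## Route

Step 1
Reactants: 1 methyl orsellinate
Product: 2 methyl 2-hydroxy-4-methoxy-6-methylbenzoate
Conditions: MeI (1.05 equiv), K2CO3, acetone, reflux
Reagents that add atoms: iodomethane, CI
Why: Williamson O-methylation: the 2-OH is held in a hydrogen bond to the ester carbonyl, so the carbonate should deprotonate and methylate only the 4-OH.

Step 2
Reactants: 2 methyl 2-hydroxy-4-methoxy-6-methylbenzoate
Product: 3 methyl 3-formyl-2-hydroxy-4-methoxy-6-methylbenzoate
Conditions: MgCl2, Et3N, (CH2O)n, MeCN, reflux; then aq. citric acid
Reagents that add atoms: formaldehyde (from paraformaldehyde), C=O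
Why: Magnesium-mediated ortho-formylation (Casnati–Skattebøl): the magnesium phenoxide delivers formaldehyde only ortho to the free hydroxyl, position 3 is the one open ortho position, and a second formaldehyde takes up the hydride.

Step 3
Reactants: 3 methyl 3-formyl-2-hydroxy-4-methoxy-6-methylbenzoate
Product: 4 methyl 2-hydroxy-3-(hydroxymethyl)-4-methoxy-6-methylbenzoate
Conditions: NaBH4, THF–MeOH, 0 °C
Reagents that add atoms: none
Why: Hydride reduction: NaBH4 should reduce the aryl aldehyde at 0 °C and leave the hindered, hydrogen-bonded methyl ester.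

Step 4
Reactants: 4 methyl 2-hydroxy-3-(hydroxymethyl)-4-methoxy-6-methylbenzoate; 5 benzyl alcohol
Product: 6 methyl 3-[(benzyloxy)methyl]-2-hydroxy-4-methoxy-6-methylbenzoate
Conditions: 5 (10 equiv), PPTS (0.1 equiv), CH2Cl2, 40 °C
Reagents that add atoms: benzyl alcohol (5), OCc1ccccc1
Why: Acid-catalysed SN1 etherification through the benzylic cation that the ortho hydroxyl and ortho methoxy groups stabilize; the large excess of benzyl alcohol should outrun self-alkylation of the arene, and the phenol cannot be benzylated by this mechanism.

Step 5
Reactants: 6 methyl 3-[(benzyloxy)methyl]-2-hydroxy-4-methoxy-6-methylbenzoate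
Product: 7 3-[(benzyloxy)methyl]-2-hydroxy-4-methoxy-6-methylbenzoic acid
Conditions: KOH (aq. 4 M), EtOH, 80 °C; then cold 1 M HCl to pH 3
Reagents that add atoms: potassium hydroxide, [K+].[OH-]
Why: Saponification (BAc2) of the hindered salicylate; the benzyl ether and the aryl methyl ether are inert to hydroxide, and the acid is freed cold and briefly to avoid decarboxylation and solvolysis of the benzylic ether.

Step 6
Reactants: 8 2,4-dihydroxy-3-methylbenzaldehyde
Product: 9 4-(benzyloxy)-2-hydroxy-3-methylbenzaldehyde
Conditions: BnBr (1.05 equiv), K2CO3, MeCN, 60 °C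
Reagents that add atoms: benzyl bromide, BrCc1ccccc1
Why: Williamson etherification: the 4-OH para to the formyl group is the more acidic and is not chelated, whereas the 2-OH is hydrogen-bonded to the aldehyde, so monobenzylation should fall on the 4-oxygen.

Step 7
Reactants: 9 4-(benzyloxy)-2-hydroxy-3-methylbenzaldehyde
Product: 10 4-(benzyloxy)-5-bromo-2-hydroxy-3-methylbenzaldehyde
Conditions: NBS (1.0 equiv), MeCN, 0 °C to rt
Reagents that add atoms: N-bromosuccinimide, O=C1CCC(=O)N1Br
Why: Electrophilic aromatic bromination: position 5 is para to the free hydroxyl and ortho to the benzyloxy group while position 6 is meta to both, so bromine should enter at position 5 only.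

Step 8
Reactants: 10 4-(benzyloxy)-5-bromo-2-hydroxy-3-methylbenzaldehyde
Product: 11 4-(benzyloxy)-5-bromo-2-(methoxymethoxy)-3-methylbenzaldehyde
Conditions: NaH, DMF, 0 °C; MOMCl, 0 °C to rt
Reagents that add atoms: chloromethyl methyl ether, COCCl
Why: Williamson-type O-alkylation: NaH breaks the hydrogen bond by forming the phenoxide, which the chloromethyl ether alkylates; the MOM ether marks this oxygen as the later ester oxygen on B2.

Step 9
Reactants: 11 4-(benzyloxy)-5-bromo-2-(methoxymethoxy)-3-methylbenzaldehyde
Product: 13 4-(benzyloxy)-5-bromo-2-(methoxymethoxy)-3-methylphenol, via aryl formate 12 (not isolated)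
Conditions: mCPBA, NaHCO3, CH2Cl2, 0 °C to rt; then K2CO3 (cat.), MeOH, 0 °C
Reagents that add atoms: 3-chloroperbenzoic acid (mCPBA), OOC(=O)c1cccc(Cl)c1
Why: Baeyer–Villiger oxidation of an electron-rich benzaldehyde (Dakin type): the aryl group with ortho and para oxygen donors migrates in preference to hydride, and mild methanolysis of the formate frees the phenol on B1 without touching the MOM or benzyl ether.

Step 10
Reactants: 13 4-(benzyloxy)-5-bromo-2-(methoxymethoxy)-3-methylphenol
Product: 14 5-(benzyloxy)-6-bromo-2-hydroxy-3-(methoxymethoxy)-4-methylbenzaldehyde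
Conditions: MgCl2, Et3N, (CH2O)n, MeCN, reflux; then aq. citric acid
Reagents that add atoms: formaldehyde (from paraformaldehyde), C=O
Why: Magnesium-mediated ortho-formylation (Casnati–Skattebøl): the only open position ortho to the free hydroxyl is B6, between the hydroxyl and the bromine, so the aldehyde should enter there.

Step 11
Reactants: 7 3-[(benzyloxy)methyl]-2-hydroxy-4-methoxy-6-methylbenzoic acid; 14 5-(benzyloxy)-6-bromo-2-hydroxy-3-(methoxymethoxy)-4-methylbenzaldehyde
Product: 15 4-(benzyloxy)-3-bromo-2-formyl-6-(methoxymethoxy)-5-methylphenyl 3-[(benzyloxy)methyl]-2-hydroxy-4-methoxy-6-methylbenzoate (depside; ester oxygen on B1)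
Conditions: DCC, DMAP (cat.), CH2Cl2, 0 °C to rt
Reagents that add atoms: none
Why: Carbodiimide esterification (Steglich type): the O-acylisourea of the salicylic acid should acylate the only free hydroxyl of 14, while the hydrogen-bonded 2-OH of the acid is too hindered to compete.

Step 12
Reactants: 15 depside with the ester oxygen on B1
Product: 16 3-[(benzyloxy)methyl]-2-[4-(benzyloxy)-3-bromo-2-formyl-6-(methoxymethoxy)-5-methylphenoxy]-4-methoxy-6-methylbenzoic acid
Conditions: K2CO3, dry DMSO, 25–50 °C; then cold 1 M HCl to pH 3
Reagents that add atoms: none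
Why: Smiles rearrangement (O-to-O aryl migration), the reaction type that turns depsides into the diaryl ethers of depsidones: the ring A phenoxide adds to B1 through a six-membered spiro Meisenheimer adduct stabilized by the ortho formyl group, and the carboxylate leaves irreversibly.

Step 13
Reactants: 16 diaryl ether acid with the MOM ether on the B2 oxygen
Product: 17 3-[(benzyloxy)methyl]-2-[4-(benzyloxy)-3-bromo-2-formyl-6-hydroxy-5-methylphenoxy]-4-methoxy-6-methylbenzoic acid
Conditions: NaHSO4·SiO2, CH2Cl2, rt
Reagents that add atoms: none
Why: Acid-catalysed acetal hydrolysis: a phenolic MOM ether is cleaved by this mild solid acid at room temperature, under which the benzyl ethers, the aldehyde and the aryl bromide should persist.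

Step 14
Reactants: 17 diaryl ether acid with free B2 hydroxyl
Product: 18 bromo aldehyde depsidone (ring C lactone from the ring A carboxyl to the B2 oxygen; ring A carries OMe, CH3 and CH2OBn; B3 CH3; B4 OBn; B5 Br; B6 CHO)
Conditions: DCC, DMAP (cat.), CH2Cl2 (0.01 M), rt
Reagents that add atoms: none
Why: Carbodiimide lactonization (Steglich type): the activated ring A carboxyl is trapped by the neighbouring B2 hydroxyl in a 7-exo-trig closure, the usual way of closing ring C of depsidones.

Step 15
Reactants: 18 bromo aldehyde depsidone; 5 benzyl alcohol
Product: 20 depsidone with ring D closed as the (R) O-benzyl acetal at the B6 lactol carbon (B4 OBn; ring A CH2OBn), via benzyl hemiacetal 19 (not isolated)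
Conditions: Pd(OAc)2 (5 mol%), DTBM-SEGPHOS (6 mol%, enantiomer chosen for the required (R) acetal), CO (1 atm), 5 (3 equiv), iPr2NEt (2 equiv), toluene, 60–70 °C
Reagents that add atoms: benzyl alcohol (5), OCc1ccccc1; carbon monoxide, [C-]#[O+]
Why: Proposed new method: zerovalent palladium formed from Pd(OAc)2 and the bisphosphine inserts into the B5–Br bond, which the ortho formyl group activates, CO inserts to give the acylpalladium bromide, and the oxygen of hemiacetal 19, formed reversibly from the B6 aldehyde and benzyl alcohol, displaces bromide on palladium and undergoes C–O reductive elimination. The closest known reaction type is the palladium-catalysed carbonylative cyclization of 2-bromobenzaldehydes with alcohols to racemic 3-alkoxyphthalides, run here with a chiral ligand as a dynamic kinetic resolution. Ring D closes in the 5-exo-trig mode by attack of the hemiacetal oxygen on the acyl carbon, which forms the B5–C(=O) and C(=O)–O bonds. The new stereocenter on B6 is set by the C2-symmetric ligand on palladium, which should pass only one of the two rapidly interconverting hemiacetal enantiomers through alkoxide binding and reductive elimination, the (R) acetal being the one wanted. The step needs intramolecular capture of the acyl complex to outrun attack by free benzyl alcohol, which would give the achiral open benzyl ester, and it needs ring C to survive; the higher acidity of the hemiacetal hydroxyl, its position next to palladium and a hindered amine in toluene in place of an alkoxide base should secure both. The O-benzyl acetal cannot open to a formyl acid, so the configuration should hold until step 16.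

Step 16
Reactants: 20 (R) tri-O-benzyl acetal depsidone
Product: 21 CNP0367167.1, the (R) lactol
Conditions: H2 (1 atm), Pd/C (10 wt%), EtOAc, rt; filtration, evaporation below 30 °C, crystallization from an aprotic solvent
Reagents that add atoms: none
Why: Catalytic hydrogenolysis cuts the three unhindered O–CH2Ph bonds and none of the bonds to the B6 lactol carbon, so the (R) lactol should be released with retention; a neutral aprotic solvent, short contact and a work-up free of base and alcohol are meant to hold back ring-chain tautomerism (epimerization) and over-reduction at the hindered benzylic carbon of the ring A hydroxymethyl group and at the lactol carbon.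

## Compound list

1 | methyl orsellinate (methyl 2,4-dihydroxy-6-methylbenzoate) | COC(=O)c1c(C)cc(O)cc1O | starting material
2 | methyl 2-hydroxy-4-methoxy-6-methylbenzoate | COC(=O)c1c(C)cc(OC)cc1O | intermediate
3 | methyl 3-formyl-2-hydroxy-4-methoxy-6-methylbenzoate | COC(=O)c1c(C)cc(OC)c(C=O)c1O | intermediate
4 | methyl 2-hydroxy-3-(hydroxymethyl)-4-methoxy-6-methylbenzoate | COC(=O)c1c(C)cc(OC)c(CO)c1O | intermediate
5 | benzyl alcohol | OCc1ccccc1 | starting material
6 | methyl 3-[(benzyloxy)methyl]-2-hydroxy-4-methoxy-6-methylbenzoate | COC(=O)c1c(C)cc(OC)c(COCc2ccccc2)c1O | intermediate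
7 | 3-[(benzyloxy)methyl]-2-hydroxy-4-methoxy-6-methylbenzoic acid | OC(=O)c1c(C)cc(OC)c(COCc2ccccc2)c1O | intermediate
8 | 2,4-dihydroxy-3-methylbenzaldehyde | O=Cc1ccc(O)c(C)c1O | starting material
9 | 4-(benzyloxy)-2-hydroxy-3-methylbenzaldehyde | O=Cc1ccc(OCc2ccccc2)c(C)c1O | intermediate
10 | 4-(benzyloxy)-5-bromo-2-hydroxy-3-methylbenzaldehyde | O=Cc1cc(Br)c(OCc2ccccc2)c(C)c1O | intermediate
11 | 4-(benzyloxy)-5-bromo-2-(methoxymethoxy)-3-methylbenzaldehyde | COCOc1c(C=O)cc(Br)c(OCc2ccccc2)c1C | intermediate
12 | 4-(benzyloxy)-5-bromo-2-(methoxymethoxy)-3-methylphenyl formate (not isolated) | COCOc1c(OC=O)cc(Br)c(OCc2ccccc2)c1C | intermediate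
13 | 4-(benzyloxy)-5-bromo-2-(methoxymethoxy)-3-methylphenol | COCOc1c(O)cc(Br)c(OCc2ccccc2)c1C | intermediate
14 | 5-(benzyloxy)-6-bromo-2-hydroxy-3-(methoxymethoxy)-4-methylbenzaldehyde | COCOc1c(O)c(C=O)c(Br)c(OCc2ccccc2)c1C | intermediate
15 | 4-(benzyloxy)-3-bromo-2-formyl-6-(methoxymethoxy)-5-methylphenyl 3-[(benzyloxy)methyl]-2-hydroxy-4-methoxy-6-methylbenzoate (depside) | COCOc1c(OC(=O)c2c(C)cc(OC)c(COCc3ccccc3)c2O)c(C=O)c(Br)c(OCc2ccccc2)c1C | intermediate
16 | 3-[(benzyloxy)methyl]-2-[4-(benzyloxy)-3-bromo-2-formyl-6-(methoxymethoxy)-5-methylphenoxy]-4-methoxy-6-methylbenzoic acid | COc1cc(C)c(C(=O)O)c(Oc2c(C=O)c(Br)c(OCc3ccccc3)c(C)c2OCOC)c1COCc1ccccc1 | intermediate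
17 | 3-[(benzyloxy)methyl]-2-[4-(benzyloxy)-3-bromo-2-formyl-6-hydroxy-5-methylphenoxy]-4-methoxy-6-methylbenzoic acid | COc1cc(C)c(C(=O)O)c(Oc2c(C=O)c(Br)c(OCc3ccccc3)c(C)c2O)c1COCc1ccccc1 | intermediate
18 | bromo aldehyde depsidone (ring A: OMe, CH3, CH2OBn; ring B: B3 CH3, B4 OBn, B5 Br, B6 CHO) | COc1cc(C)c2c(c1COCc1ccccc1)Oc1c(c(C)c(OCc3ccccc3)c(Br)c1C=O)OC2=O | intermediate
19 | benzyl hemiacetal of 18 at the B6 formyl carbon, both configurations (not isolated) | COc1cc(C)c2c(c1COCc1ccccc1)Oc1c(c(C)c(OCc3ccccc3)c(Br)c1C(O)OCc1ccccc1)OC2=O | intermediate
20 | depsidone with ring D closed as the (R) O-benzyl acetal (ring A CH2OBn, B4 OBn) | COc1cc(C)c2c(c1COCc1ccccc1)Oc1c(c(C)c(OCc3ccccc3)c3c1[C@H](OCc1ccccc1)OC3=O)OC2=O | intermediate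
21 | CNP0367167.1, (R) lactol | COc1cc(C)c2c(c1CO)Oc1c(c(C)c(O)c3c1[C@H](O)OC3=O)OC2=O | target

## Step count and risks

Total step count: 16. Longest linear sequence: 11 steps (from 8 through steps 6–16; the branch from 1 through steps 1–5 and 11–16 is equally long).

Step 15 (proposed new method). The catalyst may fail to tell the interconverting hemiacetal enantiomers apart, or the lactone may close through a free phthalidyl oxocarbenium ion outside the chiral pocket, so that the acetal forms with poor enantioselectivity. Free benzyl alcohol may also intercept the acylpalladium to give the open benzyl ester. The fallback is diastereomer resolution with a chiral, hydrogenolysable alcohol, using only known chemistry. Setting out from 18, the carbonylative cyclization is run in its known racemic form with an achiral catalyst (Pd(OAc)2, Xantphos, CO 1 atm, iPr2NEt, toluene, 80 °C) and (S)-1-phenylethanol in place of 5. This should give two epimers at the B6 acetal carbon: the (R)-B6 (1S)-1-phenylethyl acetal of the di-O-benzyl depsidone F1 and the (S)-B6 (1S)-1-phenylethyl acetal of the di-O-benzyl depsidone F2. They are diastereomers and are separated by chromatography or crystallization; F2 is not carried on. Hydrogenolysis of F1 (H2, Pd/C, EtOAc) cuts the two O–benzyl bonds and the O–CH(CH3)Ph bond without touching the acetal carbon and comes back to the route at 21.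

Step 12. The depside may lose its acyl group to carbonate or adventitious hydroxide faster than the ring A phenoxide adds to B1, whose para benzyloxy group lowers its electrophilicity; the esterification of two hindered partners in step 11 has the same weak point. The fallback is an intermolecular SNAr on an aryl fluoride, which needs no ester tether. Setting out from 14, deoxyfluorination of the phenol with PhenoFluor (2,2-difluoro-1,3-bis(2,6-diisopropylphenyl)imidazoline, CsF, toluene, 110 °C) should give 5-(benzyloxy)-6-bromo-2-fluoro-3-(methoxymethoxy)-4-methylbenzaldehyde F3, in which fluoride ortho to the formyl group is the leaving group. The dianion of 7 (Cs2CO3, DMSO, 60 °C; then cold 1 M HCl) then displaces fluoride with its phenoxide oxygen, the standard diaryl ether synthesis from 2-fluorobenzaldehydes, and the fallback comes back to the route at 16.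

Step 13. The wrong protecting group may be lost: the ring A benzyl ether sits on a benzylic carbon flanked by two oxygen-bearing ring carbons and may ionize under the acid that removes the MOM group, with loss or exchange of benzyl at that ring A benzylic carbon. The fallback takes the MOM group off before the rings are joined, when no such ether is present. Setting out from 14, 2 M HCl in THF should give the catechol 5-(benzyloxy)-6-bromo-2,3-dihydroxy-4-methylbenzaldehyde F4. DCC esterification with 7 should acylate mainly the non-chelated B2 hydroxyl to give the B2 monoester of F4 with acid 7 F5. Under the conditions of step 12 this equilibrates by 1,2-acyl shift with the B1 monoester of F4 with acid 7 F6. Only this B1 ester has its ester oxygen on the formyl-activated carbon, so the Smiles rearrangement should drain the mixture through it and deliver the diaryl ether with a free B2 hydroxyl; the route is rejoined at 17.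

## Further compounds

F1 | step 15 | (R)-B6 (1S)-1-phenylethyl acetal of the di-O-benzyl depsidone | COc1cc(C)c2c(c1COCc1ccccc1)Oc1c(c(C)c(OCc3ccccc3)c3c1[C@H](O[C@@H](C)c1ccccc1)OC3=O)OC2=O
F2 | step 15 | (S)-B6 (1S)-1-phenylethyl acetal of the di-O-benzyl depsidone | COc1cc(C)c2c(c1COCc1ccccc1)Oc1c(c(C)c(OCc3ccccc3)c3c1[C@@H](O[C@@H](C)c1ccccc1)OC3=O)OC2=O
F3 | step 12 | 5-(benzyloxy)-6-bromo-2-fluoro-3-(methoxymethoxy)-4-methylbenzaldehyde | COCOc1c(F)c(C=O)c(Br)c(OCc2ccccc2)c1C
F4 | step 13 | 5-(benzyloxy)-6-bromo-2,3-dihydroxy-4-methylbenzaldehyde | Oc1c(O)c(C=O)c(Br)c(OCc2ccccc2)c1C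
F5 | step 13 | B2 monoester of F4 with acid 7 | COc1cc(C)c(C(=O)Oc2c(C)c(OCc3ccccc3)c(Br)c(C=O)c2O)c(O)c1COCc1ccccc1
F6 | step 13 | B1 monoester of F4 with acid 7 | COc1cc(C)c(C(=O)Oc2c(C=O)c(Br)c(OCc3ccccc3)c(C)c2O)c(O)c1COCc1ccccc1
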